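## Structural features

The target is a monocyclic cyclohept-2-en-1-one; its ring atoms are numbered C1 (ketone), C2 (bearing CH2OH), C3 (=CH), C4 (CH2), C5 (quaternary), C6 and C7. C5 carries a methyl group and a 3-hydroperoxy-4-methylpent-4-enyl chain, C6 an (E)-2-acyloxyvinyl group (the enol ester of 3-methylbut-2-enoic acid) and C7 an acetonyl group, so that C1 and the acetonyl carbonyl form a 1,4-diketone. Three stereocentres stand side by side, C5 (S), C6 (S) and C7 (S), with the C6 and C7 arms trans and the C5 methyl cis to the C6 arm; the fourth (S) sits alone in the side chain, four bonds from C5, and bears the hydroperoxide. The fragile groups are the secondary allylic hydroperoxide (reduced by phosphines, sulfides and low-valent metals), the enol ester (an acyl donor with a defined double-bond geometry), the 2-hydroxymethyl enone (open to conjugate addition and to epoxidation by peroxide anions) and C7, which can epimerise next to the C1 ketone. The real difficulty is the quaternary C5 flanked by two tertiary centres on a seven-membered ring, together with a remote carbinol centre that no ring centre can control and an order of events that must keep peroxide, enol ester and enone away from reagents that destroy them. The key step uses the fact that C6 with its methyl-bearing neighbour C5 is the isopropenyl-bearing carbon of carvone, and that the arm on C6 (C4', C3') and the arm on C7 (C1', C2' and its methyl) are the two ends of carvone's methylcyclohexenone ring; the ring bond C3–C4 is then made by an ene reaction between the isopropenyl group and an aldehyde on a three-carbon chain at C7. By the usual classification this closure is a type 2 intramolecular carbonyl-ene reaction (tether on the central carbon of the ene unit), not a type 1 process; the structures of precursor and product are otherwise consistent with (S)-carvone and a trans aldol.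

## Logic of the disconnections

**33 to 24, then 21 + 23.** The O–O–C bond of the peroxyketal in 32 and, further back, the C–OO bond at the side-chain carbinol carbon of 24 are cut. The hydroperoxide is the most fragile group and its stereocentre is too remote for substrate control, so it is introduced by substitution with inversion on the (R)-sulfonate 21 using the protected hydroperoxide 23. This reduces the problem to an alcohol stereocentre. The forward step must be a clean SN2 reaction on a secondary allylic mesylate, and because peroxide anions epoxidise enones and cleave enol esters, it must come before both groups exist; the peroxide is then carried as a peroxyketal.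

**32 to 30 + 31.** The C2–CH2OH bond is cut. C2 is the nucleophilic α-carbon of the enone under amine catalysis, so one carbon (31) is added last and the free hydroxyl never needs protection. The demand is that the enol ester and the peroxyketal tolerate a nucleophilic amine in water.

**30 to 26 + 28 (through 29), and 26 to 25 to 24.** The enol O–acyl bond and the C2=C3 double bond are cut. The enol ester comes from the C6 acetaldehyde arm and the enone from loss of pivalate β to the C1 ketone, both under the same mild base. 26 arises from 24 by unmasking and oxidising two alcohols together. The demands are aldehyde-selective enolisation, (E) geometry, and no aldol between the aldehyde and the two ketones.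

**20 to 18 + 19, and 18 to 17.** The C–C bond between the carbinol carbon and the isopropenyl group is cut. An alkenylchromium addition is selective for aldehydes over the acetonyl ketone, and a chiral ligand sets the (R) configuration by reagent control. The side chain shrinks to a three-carbon aldehyde, released from a primary silyl ether.

**17 back to 13.** In the retrosynthetic sense the C2'=C3' bond is re-formed and an oxygen is put back on C1'. The acetonyl arm and the C6 arm are the ends of a methylcyclohexene, and the acetonyl CH2 is the old carvone carbonyl carbon: reduction to the carbinol (11), acylation (13), ozonolysis (14) and SmI2 cleavage of the α-acyloxy ketone (16 to 17) remove that oxygen. The gain is a trans-fused bicycle in which C6 and C7 are locked. The demands are that the ring alkene is the only alkene at the ozonolysis stage and that the new aldehyde is told apart from the new ketone (15, 16).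

**10 to 8 + 9, with 11, 12, 13 as adjustments.** The bond from C5 to the side chain is cut. Hydrogen-atom transfer to the exocyclic methylene of 8 gives the C5 methyl and a tertiary radical that adds to 9. The quaternary centre is exchanged for an alkene; the demand is addition on the face of C5 trans to the C6–C4' bond.

**8 to 7.** The C3–C4 bond is cut (key step). This opens the seven-membered ring to a 5,6-trans-disubstituted carvone, and the homoallylic alcohol with exocyclic methylene is the signature of a type 2 carbonyl-ene reaction. The demand is attack through the methylene terminus with hydrogen transfer and without loss of the β-silyloxy group.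

**7 to 4, then 1 + 2.** The C7–C1 bond is cut (aldol). The kinetic enolate of 1 reacts at C6 trans to the isopropenyl group, which sets the C6/C7 relationship of the target. 2 is bought with the silyl group already in place, so the precursor keeps the required skeleton and silyl ether but is reached in four steps from two commercial compounds.

**23 from 22, 28 from 27.** The O–C bond of 23 and the acyl–O bond of 28 are cut. 23 comes from 22 by ozonolysis in methanol, and 28 from two molecules of 27 by dehydration. Both reagents are one step from commercial materials.

## Other disconnections considered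

Alternative 1: The cut goes through C6–C7 and C4–C5. Forward, the acetoxypyranone A1 is warmed with an amine base; after loss of acetate, its two oxygen-flanked ring carbons add to the tethered (E)-trisubstituted alkene in a (5+2) cycloaddition, giving the oxygen-bridged cycloheptenone A2 with a fused methylcyclohexene.
- In its favour: one step makes the seven-membered ring, the quaternary C5 and the C6 centre. The C5/C6 relationship follows stereospecifically from alkene geometry, which is better than relying on the facial selectivity of a radical. The C2 oxymethyl group and the C2=C3 enone are present from the start, so no late hydroxymethylation is needed (also better). The cyclohexene arrives without an oxygen on C1', so nothing has to be removed there.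
- Against it here: the C4–O–C7 bridge of A2 must be excised, C7–O by reductive cleavage next to the ketone and C4–O by a separate allylic deoxygenation, and C7 is then set by protonation. The ring stereocentres of A1 are lost on ionisation to the planar dipole, so only the remote dioxolane carbon could steer the absolute sense and two diastereomeric series are to be expected; the chosen plan takes C6 and C7 from carvone. The diol acetonide has no direct route to a configurationally defined secondary allylic hydroperoxide.
- Comparison: both plans close the ring in one concerted pericyclic step. The alternative should reach a bicyclic stage about as quickly but loses the advantage in removing the bridge, and it needs the same ozonolysis and enol ester end game.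

Alternative 2: The cut is C1–C7. Forward, a triazolium-derived carbene adds to the aldehyde of A3, the acyl anion equivalent attacks the enone β-carbon in a 7-exo-trig closure and the carbene is released, giving the 2-acetonylcycloheptanone A4.
- In its favour: the 1,4-dicarbonyl pattern (C1 ketone and acetonyl ketone) appears directly in the right oxidation states, so neither ozonolysis nor removal of an oxygen is needed; on this point it is better than the chosen plan. It is organocatalytic and mild, C7 can be corrected by equilibration, and the C6 CH2O stub of A4 can be turned into the enol ester through an aldehyde and an acyloxymethylene Wittig reaction, which is an equal solution.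
- Against it here: Stetter closures of seven-membered rings from aliphatic aldehydes are far less favourable than five- and six-membered ones and compete with aldol and benzoin pathways. The vicinal quaternary C5 and tertiary C6 of A3 must be built in an open chain, so the hardest part of the problem is moved, not solved. The C2=C3 unsaturation must then be introduced away from C7 and C2 hydroxymethylated. The prenyl group would give the hydroperoxide only by unselective photooxygenation, whereas the chosen plan sets that centre by reagent control.
- Comparison: shorter after the ring closure, longer and less secure before it; overall step economy should be similar.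

Alternative 3: The cut removes C2 from between C1 and C3. Forward, dibromocarbene (CHBr3, KOt-Bu) adds to the C1=C3 double bond of the silyl enol ether A5, whose six-membered ring is assembled by a Diels–Alder reaction; cyclopropanation followed by ring opening with loss of bromide and of the silyl group gives the 2-bromocyclohept-2-enone A6.
- In its favour: C5, C6 and C7 are set on a six-membered ring, where cycloaddition rules give dependable relative control and chiral catalysts absolute control; this is arguably more secure than the radical step of the chosen plan. The bromine of A6 sits at C2, so the hydroxymethyl group can be attached by cross-coupling, which is better than an amine-catalysed hydroxymethylation beside an enol ester. The enone regiochemistry is unambiguous.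
- Against it here: a cycloaddition that creates quaternary C5 needs a trisubstituted dienophile. The enol ether A5 must be formed toward C3 and not C7. Carbene generation is strongly basic. Above all, C5 and C6 carry only one-carbon stubs, so the side chain is five carbons short and many chain-extension and protecting-group steps follow.
- Comparison: both plans hide the seven-membered ring in a six-membered precursor, but the chosen plan uses every carbon of carvone. Ring formation is more predictable in the alternative; step economy is worse.

Key step: step 5

Remark on the chemistry: the carbinol carbons C1, C3 and C1' are transient. Each is formed as a mixture of epimers, carried as such and left unassigned in the SMILES, because all three later become sp2 or CH2.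

Remark on the chemistry: compound 2 is assumed to be purchased; if not, it is two steps from 1,3-propanediol.

## Route

Step 1
Reactants: 1 (S)-carvone; 2 3-(tert-butyldimethylsilyloxy)propanal
Product: 4 trans-6-[3-(tert-butyldimethylsilyloxy)-1-hydroxypropyl]carvone (C1 epimers), via carvone lithium dienolate 3 (not isolated)
Conditions: LiN(i-Pr)2, THF, −78 °C; then 2, −78 °C; AcOH quench
Reagents that add atoms: none
Why: Kinetic deprotonation of carvone at C6 gives the cross-conjugated dienolate, and the aldol addition should take place on the face trans to the isopropenyl group, which fixes the trans C6/C7 relationship of the target; the new carbinol centre (future C1) is oxidised later.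

Step 2
Reactants: 4 aldol adduct
Product: 5 trans-6-[1,3-bis(tert-butyldimethylsilyloxy)propyl]carvone
Conditions: TBSOTf, 2,6-lutidine, CH2Cl2, −78 °C
Reagents that add atoms: tert-butyldimethylsilyl trifluoromethanesulfonate, CC(C)(C)[Si](C)(C)OS(=O)(=O)C(F)(F)F
Why: Silylation of the secondary aldol hydroxyl with a silyl triflate and a hindered pyridine is fast at low temperature and avoids retro-aldol cleavage.

Step 3
Reactants: 5 bis-silyl ether
Product: 6 trans-6-[1-(tert-butyldimethylsilyloxy)-3-hydroxypropyl]carvone
Conditions: HF·pyridine, pyridine, THF, 0 °C
Reagents that add atoms: none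
Why: Buffered HF cleaves the unhindered primary silyl ether much faster than the secondary one flanked by the ring.

Step 4
Reactants: 6 primary alcohol
Product: 7 trans-6-[1-(tert-butyldimethylsilyloxy)-3-oxopropyl]carvone (ene precursor)
Conditions: Dess–Martin periodinane, pyridine, CH2Cl2, 0 °C
Reagents that add atoms: none
Why: Dess–Martin oxidation is neutral and cold, so the β-silyloxy aldehyde should form without elimination or epimerisation next to the ketone.

Step 5
Reactants: 7 ene precursor
Product: 8 trans-fused bicyclo[5.4.0]undecenone with C3 hydroxyl, C1 silyloxy group and exocyclic methylene at C5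
Conditions: Me2AlCl (2.5 equiv), CH2Cl2, −78 → −20 °C; aq. KNaC4H4O6 (potassium sodium tartrate)
Reagents that add atoms: none
Why: Me2AlCl binds the aldehyde oxygen (a second equivalent is taken up by the enone carbonyl), and the methylene terminus of the isopropenyl group (C4) attacks the activated aldehyde carbon (C3) while an allylic hydrogen of the methyl group passes to oxygen through a six-membered transition state, so C3–C4 forms and the alkene moves to the exocyclic position at C5. The closest known reaction type is the Me2AlCl-promoted type 2 intramolecular carbonyl-ene cyclisation of 2-substituted 1-alkenes carrying an aldehyde, which gives six- and seven-membered 3-methylenecycloalkanols. The seven-membered ring closes exo with respect to the C=O and with both alkene carbons (C4 and C5) inside the new ring. The new carbinol centre C3 is set by the preference of the aluminium-bound oxygen for a pseudo-equatorial place in the chair-like transition state, but it is not needed, because C3 becomes sp2 later. The lasting centres C6 and C7 are untouched, and their trans-diequatorial arrangement on the cyclohexenone holds C3 within reach of C4 and makes the ring fusion trans. The step needs attack through the methylene terminus with hydrogen transfer, in preference to a stepwise cation that could lose a ring proton or take up chloride, and it needs the β-silyloxy aldehyde to survive; the concerted pathway, the low temperature and the methyl–aluminium bonds (which turn the alcohol–aluminium complex into an alkoxide with loss of methane and so scavenge protons) secure this, and the conjugated ring alkene is too electron-poor to compete.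

Step 6
Reactants: 8 ene product; 9 methyl acrylate
Product: 10 bicyclic methyl ester with (5S) quaternary C5 bearing methyl (cis to the C6 ring CH2) and 2-(methoxycarbonyl)ethyl
Conditions: 9 (3 equiv), Fe(acac)3 (0.3 equiv), PhSiH3, EtOH/ethylene glycol, 60 °C
Reagents that add atoms: none
Why: Hydrogen-atom transfer from an iron hydride to the 1,1-disubstituted alkene places hydrogen on the methylene (the new methyl) and leaves the tertiary C5 radical, which adds to the acrylate (Giese reaction) before reduction and protonation; the conjugated ring alkene is not a good hydrogen-atom acceptor. The acrylate should approach from the equatorial side of C5, trans to the C6–C4' bond, because the other face is screened by the ring carbons C3 and C7 and their syn-axial hydrogens.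

Step 7
Reactants: 10 bicyclic ester
Product: 11 bicyclic triol (C3 OH, C1' OH, chain CH2OH)
Conditions: LiAlH4, Et2O, −78 → 0 °C
Reagents that add atoms: none
Why: Hydride reduces the enone carbonyl in the 1,2 sense and the ester to the primary alcohol in one operation; the C1' carbinol configuration is irrelevant because this oxygen is removed in step 13.

Step 8
Reactants: 11 triol
Product: 12 chain primary triethylsilyl ether
Conditions: TESCl, imidazole, CH2Cl2, −78 °C
Reagents that add atoms: chlorotriethylsilane, CC[Si](Cl)(CC)CC
Why: The primary hydroxyl is silylated much faster than the two hindered secondary ones at low temperature.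

Step 9
Reactants: 12 diol
Product: 13 bis-pivalate (C3 OPiv, C1' OPiv)
Conditions: PivCl, pyridine, DMAP, 50 °C
Reagents that add atoms: pivaloyl chloride, CC(C)(C)C(=O)Cl
Why: Acylation of both secondary alcohols installs the leaving group for the reductive cleavage at C1' and a base-resistant, migration-resistant latent leaving group at C3 for the later enone formation.

Step 10
Reactants: 13 bis-pivalate
Product: 14 monocyclic keto aldehyde (C7 1-pivaloyloxy-2-oxopropyl, C6 2-oxoethyl)
Conditions: O3, CH2Cl2, −78 °C; Me2S
Reagents that add atoms: ozone, [O-][O+]=O
Why: The trisubstituted ring alkene is the only C=C bond present, and ozonolysis with reductive work-up cleaves C2'=C3' into the methyl ketone and the aldehyde of the future enol ester arm.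

Step 11
Reactants: 14 keto aldehyde
Product: 15 keto alcohol (C6 2-hydroxyethyl)
Conditions: LiAlH(Ot-Bu)3, THF, −78 °C
Reagents that add atoms: none
Why: The hindered alkoxyaluminium hydride reduces the aldehyde chemoselectively and should leave the ketone and the pivalates alone at low temperature; the aldehyde must be masked before the electron-transfer step.

Step 12
Reactants: 15 keto alcohol
Product: 16 primary tert-butyldimethylsilyl ether
Conditions: TBSCl, imidazole, DMF, rt
Reagents that add atoms: tert-butylchlorodimethylsilane, CC(C)(C)[Si](C)(C)Cl
Why: Standard silylation of a primary alcohol; the TBS group outlasts the triethylsilyl ether in step 14 and leaves together with the C1 silyl group in step 19.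

Step 13
Reactants: 16 α-pivaloyloxy ketone
Product: 17 acetonyl compound (C7 CH2C(O)CH3)
Conditions: SmI2, THF/MeOH, −78 °C
Reagents that add atoms: none
Why: Electron transfer to the ketone followed by loss of the α-pivalate and protonation of the samarium enolate is the known reductive cleavage of α-acyloxy ketones; it removes the old carvone oxygen and leaves C1' as the acetonyl CH2.

Step 14
Reactants: 17 triethylsilyl ether
Product: 18 chain aldehyde (C5 3-oxopropyl)
Conditions: (COCl)2, DMSO, CH2Cl2, −78 → −30 °C; Et3N
Reagents that add atoms: none
Why: Under Swern conditions a primary triethylsilyl ether is cleaved and oxidised to the aldehyde in one operation, while tert-butyldimethylsilyl ethers, the pivalate and the ketone should be unaffected.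

Step 15
Reactants: 18 chain aldehyde; 19 2-bromopropene
Product: 20 (R)-allylic alcohol (C5 (3R)-3-hydroxy-4-methylpent-4-enyl)
Conditions: 19, CrCl2, NiCl2 (cat.), chiral 2-(2-methanesulfonamidophenyl)oxazoline ligand, Et3N, THF, rt
Reagents that add atoms: none
Why: In the Nozaki–Hiyama–Kishi reaction the alkenylchromium species adds to aldehydes only, so the acetonyl ketone is spared; the centre is remote from the ring, so the enantiomer of the ligand that directs addition to the Si face of the aldehyde should set the (R) carbinol by reagent control.

Step 16
Reactants: 20 allylic alcohol
Product: 21 (R)-methanesulfonate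
Conditions: MsCl, Et3N, CH2Cl2, −30 °C; used at once
Reagents that add atoms: methanesulfonyl chloride, CS(=O)(=O)Cl
Why: Sulfonylation through the sulfene does not touch the C–O bond, so the configuration is retained; the cold, freshly made mesylate limits ionisation or allylic shift.

Step 17
Reactants: 22 2,3-dimethylbut-2-ene
Product: 23 2-methoxyprop-2-yl hydroperoxide
Conditions: O3, MeOH/CH2Cl2, −78 °C
Reagents that add atoms: ozone, [O-][O+]=O; methanol, CO
Why: Ozonolysis in methanol traps the carbonyl oxide as the α-methoxy hydroperoxide, a hydroperoxide nucleophile that carries its own acid-labile protecting group.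

Step 18
Reactants: 21 (R)-mesylate; 23 2-methoxyprop-2-yl hydroperoxide
Product: 24 (S)-peroxyketal (side-chain OOC(CH3)2OCH3)
Conditions: 23, CsOH·H2O, DMF, 0 °C
Reagents that add atoms: none
Why: Caesium 2-methoxyprop-2-yl peroxide, formed from 23 and CsOH, is a soft, weakly basic α-nucleophile that should displace the secondary allylic mesylate by SN2 with inversion, turning the (R) alcohol configuration into the (S) peroxide configuration of the target; no enone, enol ester or aldehyde is present at this stage.

Step 19
Reactants: 24 peroxyketal
Product: 25 diol (C1 OH, C6 2-hydroxyethyl)
Conditions: TBAF, AcOH, THF, rt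
Reagents that add atoms: none
Why: Fluoride removes both tert-butyldimethylsilyl ethers; buffering with acetic acid and the bulk of the pivalate should prevent acyl migration from C3 to C1, and the peroxyketal is inert to fluoride.

Step 20
Reactants: 25 diol
Product: 26 keto aldehyde (C1 ketone, C3 OPiv, C6 2-oxoethyl)
Conditions: Dess–Martin periodinane, pyridine, CH2Cl2, rt
Reagents that add atoms: none
Why: Both alcohols are oxidised under neutral conditions that leave the peroxyketal and the β-pivaloyloxy ketone intact.

Step 21
Reactants: 27 3-methylbut-2-enoic acid (2 equiv)
Product: 28 3-methylbut-2-enoic anhydride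
Conditions: 27 (2 equiv), DCC (1 equiv), CH2Cl2, 0 °C → rt; filter off the urea
Reagents that add atoms: 3-methylbut-2-enoic acid (the second molecule of 27), CC(C)=CC(=O)O
Why: One molecule of 27 adds to the carbodiimide to give the O-acylisourea, which acylates a second molecule of 27, so two acid molecules end up in the symmetrical anhydride and the water is taken up as the urea; this carbodiimide dehydration avoids the deconjugation that the acid chloride suffers with amine bases through a vinylketene.

Step 22
Reactants: 26 keto aldehyde; 28 3-methylbut-2-enoic anhydride
Product: 30 cyclohept-2-enone (E)-enol ester peroxyketal, via pivaloyloxy enol ester 29 (not isolated)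
Conditions: 28, Et3N, DMAP, CH2Cl2, 0 °C → rt; then DBU, 0 °C
Reagents that add atoms: none
Why: Amine-mediated enolisation of the aldehyde and O-acylation by the acylpyridinium give the enol ester, whereas ketones do not form enol esters under these conditions; the hindered C6 substituent should favour the (E) isomer, and the geometric isomers are separable. E1cB loss of pivalate β to the C1 ketone then gives the C2=C3 enone, and C7 stays in, or returns to, the more stable trans arrangement.

Step 23
Reactants: 30 enone enol ester; 31 formaldehyde
Product: 32 2-(hydroxymethyl)cyclohept-2-enone peroxyketal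
Conditions: 31 (37% aq.), DMAP (0.2 equiv), THF/H2O, rt
Reagents that add atoms: none
Why: Morita–Baylis–Hillman reaction: conjugate addition of DMAP to the unhindered C3, aldol addition of the enolate to formaldehyde at C2 and loss of the amine; the conjugated, β,β-disubstituted enol ester is a poor acyl donor and should survive the catalyst.

Step 24
Reactants: 32 peroxyketal
Product: 33 target hydroperoxide
Conditions: AcOH/THF/H2O, rt
Reagents that add atoms: none
Why: Mild aqueous acid hydrolyses the peroxyketal to the free hydroperoxide without touching the O–O bond, the stereocentre, the enol ester or the allylic alcohol.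

## Compound list

1 | (S)-carvone | CC1=CC[C@@H](CC1=O)C(C)=C | starting material
2 | 3-(tert-butyldimethylsilyloxy)propanal | O=CCCO[Si](C)(C)C(C)(C)C | starting material
3 | lithium dienolate of (S)-carvone (deprotonated at C6) | C=C(C)[C@H]1CC=C(C)C(O[Li])=C1 | intermediate
4 | trans-6-[3-(tert-butyldimethylsilyloxy)-1-hydroxypropyl]carvone, carbinol epimers | C=C(C)[C@H]1CC=C(C)C(=O)[C@@H]1C(O)CCO[Si](C)(C)C(C)(C)C | intermediate
5 | trans-6-[1,3-bis(tert-butyldimethylsilyloxy)propyl]carvone | C=C(C)[C@H]1CC=C(C)C(=O)[C@@H]1C(O[Si](C)(C)C(C)(C)C)CCO[Si](C)(C)C(C)(C)C | intermediate
6 | trans-6-[1-(tert-butyldimethylsilyloxy)-3-hydroxypropyl]carvone | C=C(C)[C@H]1CC=C(C)C(=O)[C@@H]1C(O[Si](C)(C)C(C)(C)C)CCO | intermediate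
7 | trans-6-[1-(tert-butyldimethylsilyloxy)-3-oxopropyl]carvone (ene precursor) | C=C(C)[C@H]1CC=C(C)C(=O)[C@@H]1C(O[Si](C)(C)C(C)(C)C)CC=O | intermediate
8 | trans-fused bicyclo[5.4.0]undecenone: C3 hydroxyl, C1 silyloxy, exocyclic methylene at C5, 2-methylcyclohex-2-enone ring fused at C6–C7 | C=C1CC(O)CC(O[Si](C)(C)C(C)(C)C)[C@H]2C(=O)C(C)=CC[C@H]12 | intermediate
9 | methyl acrylate | C=CC(=O)OC | starting material
10 | bicyclic methyl ester, (5S) quaternary C5 with methyl (cis to the C6 ring CH2) and 2-(methoxycarbonyl)ethyl | COC(=O)CC[C@@]1(C)CC(O)CC(O[Si](C)(C)C(C)(C)C)[C@H]2C(=O)C(C)=CC[C@H]12 | intermediate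
11 | bicyclic triol (C3 OH, C1' OH, chain 3-hydroxypropyl) | OCCC[C@@]1(C)CC(O)CC(O[Si](C)(C)C(C)(C)C)[C@H]2C(O)C(C)=CC[C@H]12 | intermediate
12 | chain primary triethylsilyl ether of 11 | CC[Si](CC)(CC)OCCC[C@@]1(C)CC(O)CC(O[Si](C)(C)C(C)(C)C)[C@H]2C(O)C(C)=CC[C@H]12 | intermediate
13 | C3, C1' bis-pivalate of 12 | CC[Si](CC)(CC)OCCC[C@@]1(C)CC(OC(=O)C(C)(C)C)CC(O[Si](C)(C)C(C)(C)C)[C@H]2C(OC(=O)C(C)(C)C)C(C)=CC[C@H]12 | intermediate
14 | cycloheptane keto aldehyde: C7 1-pivaloyloxy-2-oxopropyl, C6 2-oxoethyl (trans), C5 methyl and 3-(triethylsilyloxy)propyl | CC[Si](CC)(CC)OCCC[C@@]1(C)CC(OC(=O)C(C)(C)C)CC(O[Si](C)(C)C(C)(C)C)[C@@H](C(OC(=O)C(C)(C)C)C(C)=O)[C@@H]1CC=O | intermediate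
15 | keto alcohol, C6 2-hydroxyethyl | CC[Si](CC)(CC)OCCC[C@@]1(C)CC(OC(=O)C(C)(C)C)CC(O[Si](C)(C)C(C)(C)C)[C@@H](C(OC(=O)C(C)(C)C)C(C)=O)[C@@H]1CCO | intermediate
16 | primary tert-butyldimethylsilyl ether of 15 | CC[Si](CC)(CC)OCCC[C@@]1(C)CC(OC(=O)C(C)(C)C)CC(O[Si](C)(C)C(C)(C)C)[C@@H](C(OC(=O)C(C)(C)C)C(C)=O)[C@@H]1CCO[Si](C)(C)C(C)(C)C | intermediate
17 | acetonyl compound, C7 CH2C(O)CH3 | CC[Si](CC)(CC)OCCC[C@@]1(C)CC(OC(=O)C(C)(C)C)CC(O[Si](C)(C)C(C)(C)C)[C@@H](CC(C)=O)[C@@H]1CCO[Si](C)(C)C(C)(C)C | intermediate
18 | chain aldehyde, C5 3-oxopropyl | O=CCC[C@@]1(C)CC(OC(=O)C(C)(C)C)CC(O[Si](C)(C)C(C)(C)C)[C@@H](CC(C)=O)[C@@H]1CCO[Si](C)(C)C(C)(C)C | intermediate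
19 | 2-bromopropene | C=C(C)Br | starting material
20 | (R)-allylic alcohol, C5 (3R)-3-hydroxy-4-methylpent-4-enyl | C=C(C)[C@@H](CC[C@@]1(C)CC(OC(=O)C(C)(C)C)CC(O[Si](C)(C)C(C)(C)C)[C@@H](CC(C)=O)[C@@H]1CCO[Si](C)(C)C(C)(C)C)O | intermediate
21 | (R)-methanesulfonate of 20 | C=C(C)[C@@H](CC[C@@]1(C)CC(OC(=O)C(C)(C)C)CC(O[Si](C)(C)C(C)(C)C)[C@@H](CC(C)=O)[C@@H]1CCO[Si](C)(C)C(C)(C)C)OS(C)(=O)=O | intermediate
22 | 2,3-dimethylbut-2-ene | CC(C)=C(C)C | starting material
23 | 2-methoxyprop-2-yl hydroperoxide | COC(C)(C)OO | intermediate
24 | (S)-peroxyketal, side-chain OOC(CH3)2OCH3 | C=C(C)[C@H](CC[C@@]1(C)CC(OC(=O)C(C)(C)C)CC(O[Si](C)(C)C(C)(C)C)[C@@H](CC(C)=O)[C@@H]1CCO[Si](C)(C)C(C)(C)C)OOC(C)(C)OC | intermediate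
25 | diol, C1 OH and C6 2-hydroxyethyl | C=C(C)[C@H](CC[C@@]1(C)CC(OC(=O)C(C)(C)C)CC(O)[C@@H](CC(C)=O)[C@@H]1CCO)OOC(C)(C)OC | intermediate
26 | keto aldehyde, C1 ketone, C3 pivalate, C6 2-oxoethyl | C=C(C)[C@H](CC[C@@]1(C)CC(OC(=O)C(C)(C)C)CC(=O)[C@@H](CC(C)=O)[C@@H]1CC=O)OOC(C)(C)OC | intermediate
27 | 3-methylbut-2-enoic acid | CC(C)=CC(=O)O | starting material
28 | 3-methylbut-2-enoic anhydride | CC(C)=CC(=O)OC(=O)C=C(C)C | intermediate
29 | C3-pivaloyloxy cycloheptanone (E)-enol ester | C=C(C)[C@H](CC[C@@]1(C)CC(OC(=O)C(C)(C)C)CC(=O)[C@@H](CC(C)=O)[C@@H]1/C=C/OC(=O)C=C(C)C)OOC(C)(C)OC | intermediate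
30 | cyclohept-2-enone (E)-enol ester peroxyketal | C=C(C)[C@H](CC[C@@]1(C)CC=CC(=O)[C@@H](CC(C)=O)[C@@H]1/C=C/OC(=O)C=C(C)C)OOC(C)(C)OC | intermediate
31 | formaldehyde | C=O | starting material
32 | 2-(hydroxymethyl)cyclohept-2-enone peroxyketal | C=C(C)[C@H](CC[C@@]1(C)CC=C(CO)C(=O)[C@@H](CC(C)=O)[C@@H]1/C=C/OC(=O)C=C(C)C)OOC(C)(C)OC | intermediate
33 | target: (5S,6S,7S)-cyclohept-2-enone with C2 CH2OH, C5 methyl and (3S)-3-hydroperoxy-4-methylpent-4-enyl, C6 (E)-2-(3-methylbut-2-enoyloxy)vinyl, C7 acetonyl | C=C(C)[C@H](CC[C@@]1(C)CC=C(CO)C(=O)[C@@H](CC(C)=O)[C@@H]1/C=C/OC(=O)C=C(C)C)OO | target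

## Step count and least certain steps

Total: 24 steps. Longest linear sequence: 22 steps (steps 1–16, 18–20 and 22–24); steps 17 and 21 prepare reagents.

**Step 5 (key step).** The most likely failure is loss of the β-silyloxy group from the Lewis-acid-activated aldehyde, or a stepwise cationic course with proton loss into the ring or chloride capture; one C1 epimer may also cyclise slowly because its silyloxy group is forced axial. The fallback replaces the ene reaction by an intramolecular allylation that forms the same bond. It sets out from 5: allylic chlorination of the isopropenyl group (Ca(OCl)2, solid CO2, CH2Cl2/H2O) would give the allylic chloride F1, HF·pyridine the primary alcohol F2, and Dess–Martin oxidation the chloro aldehyde F3. CrCl2 in THF would then turn the allylic chloride into an allylchromium species that adds to the aldehyde through its methylene terminus, and the route is rejoined at 8.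

**Step 6.** The acrylate may approach the C5 radical from the wrong face (axial attack), or without useful facial preference, giving the C5 epimer; simple reduction of the alkene is a lesser risk. The fallback changes the order in which the two C5 substituents arrive, so that a facial preference that misplaces the acrylate chain would place the methyl carbon correctly. It sets out from 8: cross-metathesis with methyl but-3-enoate (second-generation Hoveyda–Grubbs catalyst) would give the exocyclic trisubstituted alkene F4. Hydrogen-atom-transfer hydromethylation (Fe(acac)3, PhSiH3) with formaldehyde octane-1-sulfonylhydrazone F5, made in the flask from formaldehyde and the sulfonyl hydrazide, would give the sulfonyl hydrazide adduct F6. Warming in methanol removes sulfinate and nitrogen to leave the methyl group, and the route is rejoined at 10.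

**Step 18.** Elimination to the conjugated diene, SN2' attack at the methylene terminus, or ionisation with loss of configuration may compete with direct displacement. The fallback gives up substitution for an ene reaction of singlet oxygen. It sets out from 18: Wittig reaction with isopropylidenetriphenylphosphorane at −78 °C would give the prenyl compound F7. Photooxygenation (O2, tetraphenylporphyrin, visible light; Schenck ene reaction) would give the secondary allylic hydroperoxide F8 together with its carbinol epimer and the tertiary regioisomer, because this reaction is not stereocontrolled; F8 would have to be separated by chromatography. Protection with 2-methoxypropene and pyridinium p-toluenesulfonate rejoins the route at 24.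

**Step 22.** Acylation may give a large share of the (Z)-enol ester, the aldehyde may undergo aldol reaction with one of the ketones under the basic conditions, and the amidine base may trigger base-induced fragmentation of the peroxyketal by removal of the hydrogen on the peroxide-bearing carbon. The fallback replaces enolate acylation by addition and elimination and shortens the exposure to base. It sets out from 26: 3-methylbut-2-enoyl chloride with catalytic ZnCl2 adds across the aldehyde to give the α-chloroalkyl ester F9. DBU then removes HCl by anti elimination, which favours the (E)-alkene, and removes pivalic acid from C3 in the same flask, so the route is rejoined at 30.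

**Step 23.** The amine catalyst may cleave the enol ester by acyl transfer, or the seven-membered enone may react too slowly. The fallback replaces the amine-catalysed reaction by halogenation and cross-coupling. It sets out from 30: iodine and pyridine in CH2Cl2 would give the 2-iodo enone F10, and Stille coupling with (tributylstannyl)methanol and Pd(PPh3)4 would install the hydroxymethyl group, rejoining the route at 32.

## Further compounds

F1 | step 5 | allylic chloride of 5 (2-(chloromethyl)vinyl in place of isopropenyl) | ClCC(=C)[C@H]1CC=C(C)C(=O)[C@@H]1C(O[Si](C)(C)C(C)(C)C)CCO[Si](C)(C)C(C)(C)C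
F2 | step 5 | primary alcohol from F1 | ClCC(=C)[C@H]1CC=C(C)C(=O)[C@@H]1C(O[Si](C)(C)C(C)(C)C)CCO
F3 | step 5 | chloro aldehyde from F2 | ClCC(=C)[C@H]1CC=C(C)C(=O)[C@@H]1C(O[Si](C)(C)C(C)(C)C)CC=O
F4 | step 6 | cross-metathesis product, exocyclic C5=CH–CH2CO2CH3 | COC(=O)CC=C1CC(O)CC(O[Si](C)(C)C(C)(C)C)[C@H]2C(=O)C(C)=CC[C@H]12
F5 | step 6 | formaldehyde octane-1-sulfonylhydrazone | C=NNS(=O)(=O)CCCCCCCC
F6 | step 6 | sulfonyl hydrazide adduct, C5 CH2NHNHSO2C8H17 | COC(=O)CC[C@@]1(CNNS(=O)(=O)CCCCCCCC)CC(O)CC(O[Si](C)(C)C(C)(C)C)[C@H]2C(=O)C(C)=CC[C@H]12
F7 | step 18 | prenyl compound, C5 4-methylpent-3-enyl | CC(C)=CCC[C@@]1(C)CC(OC(=O)C(C)(C)C)CC(O[Si](C)(C)C(C)(C)C)[C@@H](CC(C)=O)[C@@H]1CCO[Si](C)(C)C(C)(C)C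
F8 | step 18 | free (S)-hydroperoxide corresponding to 24 | C=C(C)[C@H](CC[C@@]1(C)CC(OC(=O)C(C)(C)C)CC(O[Si](C)(C)C(C)(C)C)[C@@H](CC(C)=O)[C@@H]1CCO[Si](C)(C)C(C)(C)C)OO
F9 | step 22 | α-chloroalkyl 3-methylbut-2-enoate from 26 (chloro carbon unassigned) | C=C(C)[C@H](CC[C@@]1(C)CC(OC(=O)C(C)(C)C)CC(=O)[C@@H](CC(C)=O)[C@@H]1CC(Cl)OC(=O)C=C(C)C)OOC(C)(C)OC
F10 | step 23 | 2-iodocyclohept-2-enone from 30 | C=C(C)[C@H](CC[C@@]1(C)CC=C(I)C(=O)[C@@H](CC(C)=O)[C@@H]1/C=C/OC(=O)C=C(C)C)OOC(C)(C)OC
A1 | alternative 1 | 6-acetoxy-2H-pyran-3(6H)-one with 4-(silyloxymethyl) group and a C2 tether holding the (Z)-methylalkene and the (E)-trisubstituted alkene | CC1(C)OC(C)(C)O[C@@H]1CC/C(C)=C/C/C=C(C)\CC2OC(OC(C)=O)C=C(CO[Si](C)(C)C(C)(C)C)C2=O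
A2 | alternative 1 | oxygen-bridged cycloheptenone fused to a methylcyclohexene | CC1(C)OC(C)(C)O[C@@H]1CC[C@@]2(C)[C@H]3C=C(CO[Si](C)(C)C(C)(C)C)C(=O)[C@@]4(O3)CC(C)=CC[C@H]24
A3 | alternative 2 | aldehyde tethered to an (E)-methyl enone | CC(C)=CCC[C@@](C)(CCCC=O)[C@@H](COCc1ccc(OC)cc1)/C=C/C(C)=O
A4 | alternative 2 | 2-acetonyl-3,4,4-substituted cycloheptanone | CC(C)=CCC[C@@]1(C)CCCC(=O)[C@@H](CC(C)=O)[C@@H]1COCc2ccc(OC)cc2
A5 | alternative 3 | trimethylsilyl enol ether (C1=C3) of the six-membered ketone | COc1ccc(COC[C@@]2(C)CC=C(O[Si](C)(C)C)[C@@H](CC3(C)OCCO3)[C@@H]2CO[Si](C)(C)C(C)(C)C)cc1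
A6 | alternative 3 | 2-bromocyclohept-2-enone with C5, C6 and C7 in place | COc1ccc(COC[C@@]2(C)CC=C(Br)C(=O)[C@@H](CC3(C)OCCO3)[C@@H]2CO[Si](C)(C)C(C)(C)C)cc1
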